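## Analysis of the target

Compound 25 is a linear, achiral pentamer of 1,3,5-trioxygenated benzene rings joined by four diaryl ether oxygens. It has no stereocentre and no configurationally stable axis, so nothing stereochemical has to be set. Ring A carries the ether oxygen to ring B at C1 and hydroxyls at C2, C4 and C6. Rings B, C and D carry the oxygen from the preceding ring at C1 (H at C2 and C6), hydroxyls at C3 and C5, and the oxygen to the next ring at C4. Ring E has its ether oxygen at C1 and hydroxyls at C3, C4 and C5. Every ring therefore holds one "hindered" oxygen flanked by two hydroxyl-bearing carbons (on C1 of ring A, on C4 of rings B to E) and one unhindered oxygen para to it, and each ether joins the hindered carbon of one ring to the unhindered carbon of the next.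

The twelve free phenols, the pyrogallol ring E and the very electron-rich rings B to D are prone to oxidation by air, above all in base, so the free polyphenol should appear only at the end. The difficulties are three:

- four aryl–oxygen bonds to carbons flanked by two oxygen substituents on electron-rich rings, which are poor partners in copper-mediated couplings and inert to substitution as they stand;
- five nearly identical rings that must be joined in a fixed number and direction;
- twelve hydroxyls that must be unveiled without forcing Lewis acids.

The strategy rests on the ten hydroxyls at C2 and C6 of ring A and at C3 and C5 of rings B to E. All ten are ortho to a hindered oxygen. If each is written as a formyl carbon, the hindered carbon becomes a 2,6-diformylaryl position that is strongly activated for displacement of fluoride, and each formyl group can afterwards be exchanged for oxygen by a peracid.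

## Retrosynthetic reasoning

**Unmasking.** Target 25 is traced to the dibenzyl ether 24 by cutting the two benzyl–oxygen bonds (ring A C4–O and ring E C4–O), and 24 to the decaformate 23 by cutting ten formyl–oxygen bonds. This order means the only basic operation (methanolysis of 23) acts on a compound whose rings are resorcinol-type. The pyrogallol ring E and the free phloroglucinol ring A appear only in the neutral hydrogenolysis that ends the route.

**Key disconnection.** Decaformate 23 is traced to the decaaldehyde 22 by replacing each of the ten ring C–O bonds ortho to a hindered oxygen with a ring C–CHO bond. These are the C2 and C6 oxygens of ring A and the C3 and C5 oxygens of rings B to E. In the forward sense a peracid must insert oxygen between ring carbon and formyl carbon ten times, with the aryl group and not the formyl hydrogen migrating each time. The gain is that 22 contains no electron-rich ring and no free phenol. Its ten formyl groups are also exactly the substituents that make its four hindered ether bonds easy to form.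

**Ring E cap.** Compound 22 is cut at the ring E C4–O bond to the fluoride 20 and benzyl alcohol 21. The C4–F carbon of ring E in 20 is flanked by two formyl groups and is the last activated position of the chain, so the hindered oxygen of ring E enters by the same substitution that builds the ethers.

**The four hindered ether bonds.** Fluorides 20, 18, 16 and 14 are each cut at the bond between the terminal ring's unhindered oxygen and the hindered carbon of the ring before it. This gives, in turn, 18, 16, 14 and 12 as electrophiles and the same building block 10 as the nucleophile each time. The chain therefore grows from ring A to ring E. This direction was chosen because a phenol silyl ether placed on the electrophilic unit would not survive the fluoride that every substitution sets free, and a freed 4-fluoro-3,5-diformylphenoxide would oligomerise without control. In 10 the roles are reversed: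

- the silyl ether is the latent nucleophile, opened by catalytic fluoride;
- its own C–F carbon is switched off because the two flanking formyl groups are masked as dioxolanes.

After each coupling, aqueous acid unmasks the two formyl groups and switches the new terminal C–F on. Exactly one ring is added per cycle, and all four bonds form without a metal.

**Two building blocks from one dialdehyde.** Both 12 (ring A, benzyl ether, activated C–F) and 10 (rings B to E, silyl ether, masked C–F) come from the dialdehyde 9. Exchange of silyl for benzyl with benzyl bromide 11 gives 12. Double acetalisation with a 1,2-diol gives 10.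

**The fluoro dialdehyde.** Compound 9 is cut at its two ring C–CHO bonds, both ortho to fluorine. The second formyl comes from lithiation of the monoacetal 6 and quenching with N,N-dimethylformamide 3, and the first from the same operation on the silyl ether 2, which is made from 4-fluorophenol 1. Fluorine directs both metalations, while the bulky silyl group shields the positions next to oxygen. The acetal step between them is needed because an aldehyde cannot be carried through an alkyllithium.

## Alternatives that were turned down

**Alternative 1:** ring D is built from open-chain pieces.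

- Disconnection: two C–C bonds of ring D, C1–C2 and C4–C5.
- Forward key step: a conjugate addition of the acetoacetate A3 to the oxygen-bearing alkyne carbon of the aryloxypropiolate A2, followed by Claisen closure of the aryloxymethyl carbon onto the propiolate ester, under magnesium-alkoxide mediation. It should give the salicylate A1 with both ring D hydroxyls free.
- For: the regiochemistry is fixed by connectivity. The hindered C4–O bond of ring D is already present in A3, where it arises from a simple alkylation. Each bond-forming event is conventional, and on this point it is stronger than ten simultaneous migrations.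
- Against: only one of the four hindered ethers is solved. The three-ring aryloxy part of A2 still contains two hindered diaryl ethers that would need copper-mediated couplings of electron-rich partners. The ynol ether A2 of a di-ortho-substituted phenol is a delicate electrophile, and its Michael adduct can expel aryloxide instead of cyclising. A1 then needs removal of the ester carbon and cleavage of ten methyl ethers with a strong Lewis acid on an oxidation-prone polyphenol.
- Comparison: the chosen route forms all four hindered ethers with one building block and ends with mild deprotection, at the price of a less certain key step.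

**Alternative 2:** all four ether bonds from oxygen to the unhindered carbon C1 of rings B to E are formed in one pot.

- Forward key step: anodic oxidation of the cap A6 together with four equivalents of syringic acid A5. Each phenoxyl oxygen bonds to the carboxyl-bearing carbon of a syringate radical with decarboxylation, aiming at the pentamer A4.
- For: this is far shorter than anything else considered and clearly stronger on step economy. The site selectivity of each bond is intrinsic.
- Against: nothing fixes the chain length. A4 and every shorter oligomer carry a terminal phenol that is more easily oxidised than A5. Quinone-ketal redistribution, typical of oxidative phenylene-oxide couplings, would shuffle chain lengths and the cap. A5 also couples with itself without A6. A statistical mixture would have to be separated, and A4 would still need eleven methyl ethers cleaved.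
- Comparison: the chosen route is much longer but adds exactly one ring per cycle through its on/off switch.

**Alternative 3:** ring C is made from the pyranone A8, itself derived from the cheap lactone A9.

- Forward key step: under magnesium-alkoxide mediation in an alcohol the lactone opens to an open-chain keto ester. The carbon carrying the aryloxy group then closes onto the ester carbonyl by Claisen condensation and aromatises, giving A7 with free hydroxyls at C3 and C5 of ring C.
- For: the plan is convergent (a two-ring piece on each side of ring C). The hindered C4–O bond of ring C is preformed by alkylation, and the isomerisation is a known, biomimetic reaction type. In convergence it is stronger than the linear chosen route.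
- Against: again only one hindered ether is solved, since each two-ring piece of A8 contains one that must come from a difficult coupling. The alkoxide can displace the hindered aryloxide at C4 of A8 by addition–elimination, cutting off the left-hand piece. A7 still needs ten methyl ethers removed.
- Comparison: the chosen route is linear but repeats one reliable cycle and needs no Lewis-acid demethylation.

Key step: step 12

## Route

Step 1
Reactants: 1 4-fluorophenol
Product: 2 (4-fluorophenoxy)triisopropylsilane
Conditions: TIPSCl, imidazole, CH2Cl2, rt
Reagents that add atoms: chlorotriisopropylsilane (TIPSCl), CC(C)[Si](Cl)(C(C)C)C(C)C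
Why: Standard O-silylation of a phenol; the bulky silyl ether survives alkyllithiums and shields the positions ortho to oxygen in the metalations that follow.

Step 2
Reactants: 2 (4-fluorophenoxy)triisopropylsilane; 3 N,N-dimethylformamide
Product: 5 2-fluoro-5-[(triisopropylsilyl)oxy]benzaldehyde, via aryllithium 4 (not isolated)
Conditions: s-BuLi, THF, −78 °C; DMF, −78 to 0 °C; 1 M HCl
Reagents that add atoms: N,N-dimethylformamide (3), CN(C)C=O
Why: Directed ortho-metalation; fluorine acidifies its ortho hydrogen and the silyl group blocks coordination at oxygen, so lithiation should occur next to fluorine, and formylation of the aryllithium with DMF gives the aldehyde; the cold temperature prevents loss of LiF to an aryne.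

Step 3
Reactants: 5 2-fluoro-5-[(triisopropylsilyl)oxy]benzaldehyde
Product: 6 2-{2-fluoro-5-[(triisopropylsilyl)oxy]phenyl}-1,3-dioxolane
Conditions: HOCH2CH2OH, p-TsOH·H2O (cat.), toluene, reflux (Dean–Stark)
Reagents that add atoms: ethylene glycol, OCCO
Why: Acid-catalysed acetalisation with azeotropic removal of water; the aryl silyl ether tolerates the catalytic acid and the dioxolane makes the carbonyl inert to s-BuLi.

Step 4
Reactants: 6 2-{2-fluoro-5-[(triisopropylsilyl)oxy]phenyl}-1,3-dioxolane; 3 N,N-dimethylformamide
Product: 9 2-fluoro-5-[(triisopropylsilyl)oxy]benzene-1,3-dicarbaldehyde, via aryllithium 7 (not isolated), via acetal aldehyde 8 (not isolated)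
Conditions: s-BuLi, THF, −78 °C; DMF, −78 to 0 °C; then 2 M HCl, THF, rt
Reagents that add atoms: N,N-dimethylformamide (3), CN(C)C=O; water, O
Why: Second directed ortho-metalation at the only remaining position next to fluorine (the other free positions lie next to the bulky silyl ether), formylation with DMF, and acetal hydrolysis in the acidic work-up; aryl triisopropylsilyl ethers withstand dilute aqueous acid at room temperature.

Step 5
Reactants: 9 2-fluoro-5-[(triisopropylsilyl)oxy]benzene-1,3-dicarbaldehyde
Product: 10 2,2'-{2-fluoro-5-[(triisopropylsilyl)oxy]-1,3-phenylene}bis(1,3-dioxolane)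
Conditions: HOCH2CH2OH (excess), p-TsOH·H2O (cat.), toluene, reflux (Dean–Stark)
Reagents that add atoms: ethylene glycol, OCCO
Why: Double acetalisation; it removes both acceptor groups that flank fluorine, so that the C–F carbon of this building block is no longer an SNAr electrophile.

Step 6
Reactants: 9 2-fluoro-5-[(triisopropylsilyl)oxy]benzene-1,3-dicarbaldehyde; 11 benzyl bromide
Product: 12 5-(benzyloxy)-2-fluorobenzene-1,3-dicarbaldehyde
Conditions: CsF, BnBr (excess), DMF, 0 °C to rt
Reagents that add atoms: benzyl bromide (11), BrCc1ccccc1
Why: One-pot fluoride desilylation and Williamson benzylation; the phenoxide is trapped by the excess of the reactive benzyl halide as it forms, which should keep it from attacking the activated C–F of a second molecule.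

Step 7
Reactants: 12 5-(benzyloxy)-2-fluorobenzene-1,3-dicarbaldehyde; 10 2,2'-{2-fluoro-5-[(triisopropylsilyl)oxy]-1,3-phenylene}bis(1,3-dioxolane)
Product: 14 5-(benzyloxy)-2-(4-fluoro-3,5-diformylphenoxy)benzene-1,3-dicarbaldehyde (rings A–B, tetraaldehyde, F at C4 of ring B), via bis-dioxolane dimer 13 (not isolated)
Conditions: CsF (0.3 equiv), DMF, rt to 40 °C; then 2 M HCl, THF, 40 °C
Reagents that add atoms: water, O
Why: Fluoride-relayed SNAr: fluoride opens the silyl ether of 10, the phenoxide displaces the fluoride flanked by two formyl groups in 12, and the fluoride set free carries the chain; the new terminal C–F is flanked by acetals and cannot react further, so only one unit adds. Acetal hydrolysis then unmasks the two formyl groups of ring B and activates its C–F.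

Step 8
Reactants: 14 rings A–B tetraaldehyde fluoride; 10 2,2'-{2-fluoro-5-[(triisopropylsilyl)oxy]-1,3-phenylene}bis(1,3-dioxolane)
Product: 16 5-(benzyloxy)-2-[4-(4-fluoro-3,5-diformylphenoxy)-3,5-diformylphenoxy]benzene-1,3-dicarbaldehyde (rings A–C, hexaaldehyde, F at C4 of ring C), via bis-dioxolane trimer 15 (not isolated)
Conditions: CsF (0.3 equiv), DMF, rt to 40 °C; then 2 M HCl, THF, 40 °C
Reagents that add atoms: water, O
Why: Same fluoride-relayed SNAr and acetal hydrolysis as in step 7; fluoride at a 2,6-diformyl carbon is displaced far faster than aryloxide at the equally flanked ether carbon already present, which should keep the chain intact.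

Step 9
Reactants: 16 rings A–C hexaaldehyde fluoride; 10 2,2'-{2-fluoro-5-[(triisopropylsilyl)oxy]-1,3-phenylene}bis(1,3-dioxolane)
Product: 18 rings A–D octaaldehyde fluoride (ring A as 4-(benzyloxy)-2,6-diformylphenyl, rings B and C as 3,5-diformyl-1,4-phenylenedioxy units, ring D as 4-fluoro-3,5-diformylphenoxy), via bis-dioxolane tetramer 17 (not isolated)
Conditions: CsF (0.3 equiv), DMF, rt to 40 °C; then 2 M HCl, THF, 40 °C
Reagents that add atoms: water, O
Why: Third cycle of the same SNAr and hydrolysis sequence; the electrophile becomes more reactive with each ring because the para substituent of the terminal C–F is now an electron-poor aryloxy group.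

Step 10
Reactants: 18 rings A–D octaaldehyde fluoride; 10 2,2'-{2-fluoro-5-[(triisopropylsilyl)oxy]-1,3-phenylene}bis(1,3-dioxolane)
Product: 20 rings A–E decaaldehyde fluoride (as 18 with a further 3,5-diformyl-1,4-phenylenedioxy ring D and ring E as 4-fluoro-3,5-diformylphenoxy), via bis-dioxolane pentamer 19 (not isolated)
Conditions: CsF (0.3 equiv), DMF, rt to 40 °C; then 2 M HCl, THF, 40 °C
Reagents that add atoms: water, O
Why: Fourth cycle of the fluoride-relayed SNAr and acetal hydrolysis; it forms the last hindered diaryl ether and leaves an activated C–F at C4 of ring E.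

Step 11
Reactants: 20 rings A–E decaaldehyde fluoride; 21 benzyl alcohol
Product: 22 decaformyl pentamer with benzyl ethers at C4 of ring A and C4 of ring E
Conditions: BnOH, K2CO3, DMF, 0 °C to rt
Reagents that add atoms: benzyl alcohol (21), OCc1ccccc1
Why: SNAr of the terminal fluoride by benzyl alkoxide; the strong preference of SNAr for fluoride over aryloxide as the group at the attacked carbon should direct the alkoxide to C4 of ring E and not to the four internal ether carbons, and the carbonate base keeps the alkoxide concentration low.

Step 12
Reactants: 22 decaformyl pentamer dibenzyl ether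
Product: 23 decaformate pentamer dibenzyl ether (formyloxy at C2 and C6 of ring A and at C3 and C5 of rings B to E)
Conditions: mCPBA (30 equiv), CH2Cl2, 0 °C to reflux, no added base
Reagents that add atoms: meta-chloroperoxybenzoic acid (mCPBA), OOC(=O)c1cccc(Cl)c1
Why: The peracid adds to each formyl group to give a Criegee adduct, which collapses by 1,2-shift of the aryl carbon from carbon to oxygen with loss of 3-chlorobenzoate, so each ring C–CHO bond becomes a ring C–O bond of an aryl formate. The closest known reaction is the Baeyer–Villiger (Dakin-type) oxidation of ortho-alkoxy- and ortho-aryloxybenzaldehydes to aryl formates with peracids. No ring is closed and no stereocentre is formed. The selectivity needed is migration of aryl over the formyl hydrogen at each of ten sites. It is secured by the ether oxygen ortho to every formyl-bearing carbon, whose lone pair stabilises the electron-deficient migrating carbon, and by the ortho substituent that twists the Criegee adduct out of the ring plane. No base is added, because base promotes fragmentation of the adduct with loss of the formyl hydrogen to the carboxylic acid, while the 3-chlorobenzoic acid set free catalyses the aryl shift. A formyloxy group meta to the remaining formyl group withdraws about as much as the formyl it replaces, so the ten events should be nearly independent and no acceleration along the way is counted on. Benzyl ethers and diaryl ethers are inert to the peracid, and anhydrous conditions keep the formates on, so that no free electron-rich phenol meets the oxidant.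

Step 13
Reactants: 23 decaformate pentamer dibenzyl ether
Product: 24 decahydroxy pentamer dibenzyl ether (hydroxyls at C2 and C6 of ring A and at C3 and C5 of rings B to E; benzyl ethers at C4 of rings A and E)
Conditions: K2CO3 (cat.), degassed MeOH–THF, Ar, 0 °C to rt
Reagents that add atoms: none
Why: Transesterification of aryl formates to methyl formate is fast with catalytic base; at this stage every ring is a resorcinol-type diol with its third oxygen still etherified, which limits sensitivity to traces of air.

Step 14
Reactants: 24 decahydroxy pentamer dibenzyl ether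
Product: 25 target dodecaphenol (CNP0308003.0)
Conditions: H2 (1 atm), 10% Pd/C, degassed MeOH–EtOAc, rt; filtration under Ar
Reagents that add atoms: none
Why: Hydrogenolysis of the two aryl benzyl ethers under neutral conditions; diaryl ethers are stable to Pd/C at ambient pressure, and the pyrogallol ring E is set free only here, without base.

## Compound list

1 | 4-fluorophenol | Oc1ccc(F)cc1 | starting material
2 | (4-fluorophenoxy)triisopropylsilane | CC(C)[Si](Oc1ccc(F)cc1)(C(C)C)C(C)C | intermediate
3 | N,N-dimethylformamide | CN(C)C=O | starting material
4 | 2-fluoro-5-[(triisopropylsilyl)oxy]phenyllithium | [Li]c1cc(O[Si](C(C)C)(C(C)C)C(C)C)ccc1F | intermediate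
5 | 2-fluoro-5-[(triisopropylsilyl)oxy]benzaldehyde | O=Cc1cc(O[Si](C(C)C)(C(C)C)C(C)C)ccc1F | intermediate
6 | 2-{2-fluoro-5-[(triisopropylsilyl)oxy]phenyl}-1,3-dioxolane | Fc1ccc(O[Si](C(C)C)(C(C)C)C(C)C)cc1C1OCCO1 | intermediate
7 | 3-(1,3-dioxolan-2-yl)-2-fluoro-5-[(triisopropylsilyl)oxy]phenyllithium | [Li]c1cc(O[Si](C(C)C)(C(C)C)C(C)C)cc(C2OCCO2)c1F | intermediate
8 | 3-(1,3-dioxolan-2-yl)-2-fluoro-5-[(triisopropylsilyl)oxy]benzaldehyde | O=Cc1cc(O[Si](C(C)C)(C(C)C)C(C)C)cc(C2OCCO2)c1F | intermediate
9 | 2-fluoro-5-[(triisopropylsilyl)oxy]benzene-1,3-dicarbaldehyde | O=Cc1cc(O[Si](C(C)C)(C(C)C)C(C)C)cc(C=O)c1F | intermediate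
10 | 2,2'-{2-fluoro-5-[(triisopropylsilyl)oxy]-1,3-phenylene}bis(1,3-dioxolane) | CC(C)[Si](Oc1cc(C2OCCO2)c(F)c(C2OCCO2)c1)(C(C)C)C(C)C | intermediate
11 | benzyl bromide | BrCc1ccccc1 | starting material
12 | 5-(benzyloxy)-2-fluorobenzene-1,3-dicarbaldehyde | O=Cc1cc(OCc2ccccc2)cc(C=O)c1F | intermediate
13 | 5-(benzyloxy)-2-[4-fluoro-3,5-bis(1,3-dioxolan-2-yl)phenoxy]benzene-1,3-dicarbaldehyde | O=Cc1cc(OCc2ccccc2)cc(C=O)c1Oc1cc(C2OCCO2)c(F)c(C2OCCO2)c1 | intermediate
14 | 5-(benzyloxy)-2-(4-fluoro-3,5-diformylphenoxy)benzene-1,3-dicarbaldehyde | O=Cc1cc(OCc2ccccc2)cc(C=O)c1Oc1cc(C=O)c(F)c(C=O)c1 | intermediate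
15 | rings A–C trimer, rings A and B as dialdehydes, ring C as 4-fluoro-3,5-bis(1,3-dioxolan-2-yl)phenoxy | O=Cc1cc(OCc2ccccc2)cc(C=O)c1Oc1cc(C=O)c(Oc2cc(C3OCCO3)c(F)c(C3OCCO3)c2)c(C=O)c1 | intermediate
16 | 5-(benzyloxy)-2-[4-(4-fluoro-3,5-diformylphenoxy)-3,5-diformylphenoxy]benzene-1,3-dicarbaldehyde | O=Cc1cc(OCc2ccccc2)cc(C=O)c1Oc1cc(C=O)c(Oc2cc(C=O)c(F)c(C=O)c2)c(C=O)c1 | intermediate
17 | rings A–D tetramer, rings A to C as dialdehydes, ring D as 4-fluoro-3,5-bis(1,3-dioxolan-2-yl)phenoxy | O=Cc1cc(OCc2ccccc2)cc(C=O)c1Oc1cc(C=O)c(Oc2cc(C=O)c(Oc3cc(C4OCCO4)c(F)c(C4OCCO4)c3)c(C=O)c2)c(C=O)c1 | intermediate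
18 | rings A–D octaaldehyde, ring D as 4-fluoro-3,5-diformylphenoxy | O=Cc1cc(OCc2ccccc2)cc(C=O)c1Oc1cc(C=O)c(Oc2cc(C=O)c(Oc3cc(C=O)c(F)c(C=O)c3)c(C=O)c2)c(C=O)c1 | intermediate
19 | rings A–E pentamer, rings A to D as dialdehydes, ring E as 4-fluoro-3,5-bis(1,3-dioxolan-2-yl)phenoxy | O=Cc1cc(OCc2ccccc2)cc(C=O)c1Oc1cc(C=O)c(Oc2cc(C=O)c(Oc3cc(C=O)c(Oc4cc(C5OCCO5)c(F)c(C5OCCO5)c4)c(C=O)c3)c(C=O)c2)c(C=O)c1 | intermediate
20 | rings A–E decaaldehyde, ring E as 4-fluoro-3,5-diformylphenoxy | O=Cc1cc(OCc2ccccc2)cc(C=O)c1Oc1cc(C=O)c(Oc2cc(C=O)c(Oc3cc(C=O)c(Oc4cc(C=O)c(F)c(C=O)c4)c(C=O)c3)c(C=O)c2)c(C=O)c1 | intermediate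
21 | benzyl alcohol | OCc1ccccc1 | starting material
22 | decaformyl pentamer, benzyl ethers at C4 of rings A and E | O=Cc1cc(OCc2ccccc2)cc(C=O)c1Oc1cc(C=O)c(Oc2cc(C=O)c(Oc3cc(C=O)c(Oc4cc(C=O)c(OCc5ccccc5)c(C=O)c4)c(C=O)c3)c(C=O)c2)c(C=O)c1 | intermediate
23 | decaformate pentamer, benzyl ethers at C4 of rings A and E | O=COc1cc(OCc2ccccc2)cc(OC=O)c1Oc1cc(OC=O)c(Oc2cc(OC=O)c(Oc3cc(OC=O)c(Oc4cc(OC=O)c(OCc5ccccc5)c(OC=O)c4)c(OC=O)c3)c(OC=O)c2)c(OC=O)c1 | intermediate
24 | decahydroxy pentamer, benzyl ethers at C4 of rings A and E | Oc1cc(OCc2ccccc2)cc(O)c1Oc1cc(O)c(Oc2cc(O)c(Oc3cc(O)c(Oc4cc(O)c(OCc5ccccc5)c(O)c4)c(O)c3)c(O)c2)c(O)c1 | intermediate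
25 | CNP0308003.0, dodecahydroxy pentamer | Oc1cc(O)c(Oc2cc(O)c(Oc3cc(O)c(Oc4cc(O)c(Oc5cc(O)c(O)c(O)c5)c(O)c4)c(O)c3)c(O)c2)c(O)c1 | target

## Step count and least certain steps

Total: 14 steps. Longest linear sequence: 13 steps (steps 1 to 5 and 7 to 14; step 6 is the branch from 9 to the ring A unit 12).

**Step 12 (key step).** The most likely failure is migration of the formyl hydrogen in some of the ten Criegee adducts, giving carboxylic acids. Each formyl-bearing ring still carries a second acceptor, and the ortho ether oxygen is twisted and donates less than in a simple anisaldehyde. With ten events a small leak per site costs most of the material. A change of oxidant (H2O2 with catalytic diphenyl diselenide, which favours aryl migration in weakly activated benzaldehydes) would be tried first. The fallback changes the migrating partner and sets out from 22: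

1. Tenfold addition of MeMgBr in THF at −78 °C should give the deca(1-hydroxyethyl) pentamer F1, a mixture of diastereomers that is of no consequence.
2. Oxidation with Dess–Martin periodinane should give the decaacetyl pentamer F2.
3. Baeyer–Villiger oxidation with mCPBA and trifluoroacetic acid in CH2Cl2 should give the decaacetate pentamer F3, because methyl migrates far less readily than aryl.
4. Methanolysis of F3 under the conditions of step 13 returns to 24.

**Step 10 (last chain extension).** With four activated ether carbons already in the electrophile, exchange of aryloxide at an internal ether carbon by phenoxide or fluoride could shuffle chain lengths. Acetal hydrolysis on a sparingly soluble decaaldehyde could also stall. Isolation of 19 before hydrolysis is the simple remedy. The fallback replaces the last two substitutions by one union with a pre-capped ring E and sets out from 9 and 18: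

1. CsF and 4-methoxybenzyl chloride in DMF convert 9 into 2-fluoro-5-[(4-methoxybenzyl)oxy]benzene-1,3-dicarbaldehyde F4.
2. Benzyl alcohol 21 and K2CO3 in DMF give 2-(benzyloxy)-5-[(4-methoxybenzyl)oxy]benzene-1,3-dicarbaldehyde F5.
3. Trifluoroacetic acid with anisole in CH2Cl2 gives 2-(benzyloxy)-5-hydroxybenzene-1,3-dicarbaldehyde F6.
4. F6 and 18 with K2CO3 in DMF give 22 directly.

**Step 11 (benzyl cap).** Benzyl alkoxide may add to formyl groups and start hydride-transfer side reactions, or attack an internal ether carbon and cut the chain. The fallback delivers the oxygen with a weakly basic oxime and alkylates afterwards, setting out from 20: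

1. (E)-Benzaldoxime and K2CO3 in DMSO should give the O-aryl oxime F7, which fragments in the flask with loss of benzonitrile to the rings A–E decaaldehyde with a free hydroxyl at C4 of ring E, F8.
2. Benzyl bromide 11 and K2CO3 in DMF then give 22.

**Step 6 (silyl to benzyl exchange).** The phenoxide set free from 9 could attack the activated C–F of 9 or 12 before it is benzylated, giving diaryl ether oligomers. The fallback performs the exchange on the ring whose C–F is switched off and sets out from 10:

1. CsF and benzyl bromide 11 in DMF give 2,2'-[5-(benzyloxy)-2-fluoro-1,3-phenylene]bis(1,3-dioxolane) F9.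
2. 2 M HCl in THF hydrolyses F9 to 12.

**Step 14 (final hydrogenolysis).** Oxidation of ring E and of the electron-rich rings during removal of the catalyst, and adsorption of the polyphenol on carbon, are the likely losses. The fallback reverses the order of the last two steps and sets out from 23:

1. Hydrogenolysis with H2 and Pd/C in EtOAc should give the decaformate with free hydroxyls at C4 of rings A and E, F10, which is protected against air by its ten formates.
2. HCl in degassed methanol then gives 25. The only by-product is volatile, and no catalyst has to be filtered from the free polyphenol.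

## Further compounds

F1 | step 12 | deca(1-hydroxyethyl) pentamer dibenzyl ether, mixture of diastereomers | CC(O)c1cc(OCc2ccccc2)cc(C(C)O)c1Oc1cc(C(C)O)c(Oc2cc(C(C)O)c(Oc3cc(C(C)O)c(Oc4cc(C(C)O)c(OCc5ccccc5)c(C(C)O)c4)c(C(C)O)c3)c(C(C)O)c2)c(C(C)O)c1
F2 | step 12 | decaacetyl pentamer dibenzyl ether | CC(=O)c1cc(OCc2ccccc2)cc(C(C)=O)c1Oc1cc(C(C)=O)c(Oc2cc(C(C)=O)c(Oc3cc(C(C)=O)c(Oc4cc(C(C)=O)c(OCc5ccccc5)c(C(C)=O)c4)c(C(C)=O)c3)c(C(C)=O)c2)c(C(C)=O)c1
F3 | step 12 | decaacetate pentamer dibenzyl ether | CC(=O)Oc1cc(OCc2ccccc2)cc(OC(C)=O)c1Oc1cc(OC(C)=O)c(Oc2cc(OC(C)=O)c(Oc3cc(OC(C)=O)c(Oc4cc(OC(C)=O)c(OCc5ccccc5)c(OC(C)=O)c4)c(OC(C)=O)c3)c(OC(C)=O)c2)c(OC(C)=O)c1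
F4 | step 10 | 2-fluoro-5-[(4-methoxybenzyl)oxy]benzene-1,3-dicarbaldehyde | COc1ccc(COc2cc(C=O)c(F)c(C=O)c2)cc1
F5 | step 10 | 2-(benzyloxy)-5-[(4-methoxybenzyl)oxy]benzene-1,3-dicarbaldehyde | COc1ccc(COc2cc(C=O)c(OCc3ccccc3)c(C=O)c2)cc1
F6 | step 10 | 2-(benzyloxy)-5-hydroxybenzene-1,3-dicarbaldehyde | O=Cc1cc(O)cc(C=O)c1OCc1ccccc1
F7 | step 11 | rings A–E decaaldehyde with (E)-benzylideneaminooxy group at C4 of ring E | O=Cc1cc(OCc2ccccc2)cc(C=O)c1Oc1cc(C=O)c(Oc2cc(C=O)c(Oc3cc(C=O)c(Oc4cc(C=O)c(O/N=C/c5ccccc5)c(C=O)c4)c(C=O)c3)c(C=O)c2)c(C=O)c1
F8 | step 11 | rings A–E decaaldehyde with free hydroxyl at C4 of ring E | O=Cc1cc(OCc2ccccc2)cc(C=O)c1Oc1cc(C=O)c(Oc2cc(C=O)c(Oc3cc(C=O)c(Oc4cc(C=O)c(O)c(C=O)c4)c(C=O)c3)c(C=O)c2)c(C=O)c1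
F9 | step 6 | 2,2'-[5-(benzyloxy)-2-fluoro-1,3-phenylene]bis(1,3-dioxolane) | Fc1c(C2OCCO2)cc(OCc2ccccc2)cc1C1OCCO1
F10 | step 14 | decaformate pentamer with free hydroxyls at C4 of rings A and E | O=COc1cc(O)cc(OC=O)c1Oc1cc(OC=O)c(Oc2cc(OC=O)c(Oc3cc(OC=O)c(Oc4cc(OC=O)c(O)c(OC=O)c4)c(OC=O)c3)c(OC=O)c2)c(OC=O)c1
A1 | alternative 1 | pentamer with ring D as methyl 3,5-dihydroxy salicylate-type ring, other hydroxyls as methyl ethers | COc1cc(OC)c(Oc2cc(OC)c(Oc3cc(OC)c(Oc4cc(O)c(Oc5cc(OC)c(OC)c(OC)c5)c(O)c4C(=O)OC)c(OC)c3)c(OC)c2)c(OC)c1
A2 | alternative 1 | methyl 3-(aryloxy)propiolate carrying the rings A–C trimer on oxygen | COC(=O)C#COc1c(OC)cc(Oc2c(OC)cc(Oc3c(OC)cc(OC)cc3OC)cc2OC)cc1OC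
A3 | alternative 1 | methyl 3-oxo-4-(3,4,5-trimethoxyphenoxy)butanoate | COC(=O)CC(=O)COc1cc(OC)c(OC)c(OC)c1
A4 | alternative 2 | undeca-O-methyl pentamer with free hydroxyl at C4 of ring E | COc1cc(OC)c(Oc2cc(OC)c(Oc3cc(OC)c(Oc4cc(OC)c(Oc5cc(OC)c(O)c(OC)c5)c(OC)c4)c(OC)c3)c(OC)c2)c(OC)c1
A5 | alternative 2 | syringic acid | COc1cc(C(=O)O)cc(OC)c1O
A6 | alternative 2 | 2,4,6-trimethoxyphenol | COc1cc(OC)c(O)c(OC)c1
A7 | alternative 3 | pentamer with free hydroxyls at C3 and C5 of ring C, other hydroxyls as methyl ethers | COc1cc(OC)c(Oc2cc(OC)c(Oc3cc(O)c(Oc4cc(OC)c(Oc5cc(OC)c(OC)c(OC)c5)c(OC)c4)c(O)c3)c(OC)c2)c(OC)c1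
A8 | alternative 3 | 4-(aryloxy)-6-(aryloxymethyl)-2H-pyran-2-one carrying the rings A–B and D–E units | O=C1C=C(Oc2c(OC)cc(Oc3c(OC)cc(OC)cc3OC)cc2OC)C=C(COc2cc(OC)c(Oc3cc(OC)c(OC)c(OC)c3)c(OC)c2)O1
A9 | alternative 3 | 4-hydroxy-6-methyl-2H-pyran-2-one (triacetic acid lactone) | CC1=CC(O)=CC(=O)O1
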